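**Plan**

- Retrosynthesis: the O–benzyl bond on the 5‑oxygenated indole is cut first. The four methoxy groups of the central ring are then traced back, two to the carbonyl oxygens of a 1,4‑benzoquinone (reductive O‑methylation) and two to C–Cl carbons (methoxide for chloride).
- The two aryl–indole C3 bonds are then cut at the quinone level, the bond to the 5‑oxygenated indole first and the bond to the 6‑methoxyindole second, leaving 2,5‑dichloro‑1,4‑benzoquinone.
- Enabling feature: the central benzene ring carries oxygen on four carbons, two of them para to each other, so it is the reduced, methylated form of a cyclohexa‑2,5‑diene‑1,4‑dione. The unsubstituted ring carbons of that dione are Michael acceptors for the enamine‑like C3 of an indole, so no halide or boron handle is needed on either partner.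
- Forward: 6‑methoxyindole adds to the dichloroquinone, then 5‑benzyloxyindole adds to the last ring C–H (each followed by re‑oxidation). Chloride is exchanged for methoxide, reductive methylation aromatizes the central ring, and hydrogenolysis frees the 5‑hydroxyl. No ring is built; all three ring systems are purchased.
- Stereochemistry: the target has no stereocentre, and both aryl–indole axes are flanked on the central ring by two identical methoxy groups, so no stereocontrol is needed.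

Key step: step 2

Remark on the chemistry: the 5‑hydroxyl is carried as its benzyl ether so that it stays unmethylated when the central‑ring oxygens are methylated; compounds 1, 2 and 5 are taken as purchased.

**Step 1**
Reactants: 1 6‑methoxy‑1H‑indole; 2 2,5‑dichloro‑1,4‑benzoquinone
Product: 4 2,5‑dichloro‑3‑(6‑methoxy‑1H‑indol‑3‑yl)cyclohexa‑2,5‑diene‑1,4‑dione, via hydroquinone adduct 3 (not isolated)
Conditions: 2 (1.5 equiv), conc. HCl (cat.), THF, rt; then DDQ (1 equiv), rt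
Reagents that add atoms: none
Why: Acid‑promoted Friedel–Crafts‑type conjugate (Michael) addition of indole C3 to an unsubstituted carbon of the chloroquinone should give hydroquinone 3 after tautomerisation, which DDQ dehydrogenates back to the quinone level; no stereocentre is formed.

**Step 2**
Reactants: 4 2,5‑dichloro‑3‑(6‑methoxy‑1H‑indol‑3‑yl)cyclohexa‑2,5‑diene‑1,4‑dione; 5 5‑(benzyloxy)‑1H‑indole
Product: 7 2‑[5‑(benzyloxy)‑1H‑indol‑3‑yl]‑3,6‑dichloro‑5‑(6‑methoxy‑1H‑indol‑3‑yl)cyclohexa‑2,5‑diene‑1,4‑dione, via hydroquinone adduct 6 (not isolated)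
Conditions: 5 (1.2 equiv), conc. H2SO4 (cat.), THF, rt; then DDQ (1 equiv), rt
Reagents that add atoms: none
Why: Protonation of a carbonyl oxygen of 4 activates the quinone, C3 of indole 5 attacks C6 (the only ring carbon that bears hydrogen, β to the C4 carbonyl), and loss of the indole C3 proton plus enolisation should give the aromatic hydroquinone 6, which DDQ dehydrogenates to quinone 7. The closest known reaction type is the acid‑promoted conjugate addition of indoles to halo‑1,4‑benzoquinones with re‑oxidation of the hydroquinone adduct, a formal C–H/C–H union. No ring is closed and no stereocentre is formed, and the new aryl–indole axis is not stereogenic in the target. Site selectivity on the quinone is needed: C6 is the only unsubstituted and least hindered acceptor carbon, the chlorine‑bearing carbons are shielded and made less electrophilic by chlorine lone‑pair donation, and the C2=C3 double bond is deactivated by the indolyl donor, so over‑addition is also excluded. Site selectivity on the indole is needed: C3 is the enamine β‑carbon, and the benzyl ether keeps the 5‑oxygen from acting as a free phenol that would activate C4 and C6 or be oxidised by DDQ. Chemoselectivity in the oxidation rests on the hydroquinone being far easier to oxidise than either indole or the benzyl ether.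

**Step 3**
Reactants: 7 2‑[5‑(benzyloxy)‑1H‑indol‑3‑yl]‑3,6‑dichloro‑5‑(6‑methoxy‑1H‑indol‑3‑yl)cyclohexa‑2,5‑diene‑1,4‑dione
Product: 8 2‑[5‑(benzyloxy)‑1H‑indol‑3‑yl]‑3,6‑dimethoxy‑5‑(6‑methoxy‑1H‑indol‑3‑yl)cyclohexa‑2,5‑diene‑1,4‑dione
Conditions: NaOMe (excess), MeOH/THF, 0 °C to rt
Reagents that add atoms: sodium methoxide, [Na+].[O-]C
Why: Each chlorine sits on the β‑carbon of a vinylogous acyl chloride, so methoxide should replace both by addition–elimination (nucleophilic vinylic substitution) without touching the benzyl ether or the indole N–H groups.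

**Step 4**
Reactants: 8 2‑[5‑(benzyloxy)‑1H‑indol‑3‑yl]‑3,6‑dimethoxy‑5‑(6‑methoxy‑1H‑indol‑3‑yl)cyclohexa‑2,5‑diene‑1,4‑dione
Product: 10 5‑(benzyloxy)‑3‑[4‑(6‑methoxy‑1H‑indol‑3‑yl)‑2,3,5,6‑tetramethoxyphenyl]‑1H‑indole, via hydroquinone 9 (not isolated)
Conditions: Na2S2O4, THF/H2O, rt; then Me2SO4, K2CO3, acetone, reflux, N2
Reagents that add atoms: dimethyl sulfate, COS(=O)(=O)OC
Why: Dithionite reduction aromatizes the central ring to the hydroquinone, and Williamson O‑methylation under a carbonate base (reductive methylation of a quinone) should alkylate the two phenols while leaving the much less acidic indole N–H groups untouched.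

**Step 5**
Reactants: 10 5‑(benzyloxy)‑3‑[4‑(6‑methoxy‑1H‑indol‑3‑yl)‑2,3,5,6‑tetramethoxyphenyl]‑1H‑indole
Product: 11 3‑[4‑(6‑methoxy‑1H‑indol‑3‑yl)‑2,3,5,6‑tetramethoxyphenyl]‑1H‑indol‑5‑ol
Conditions: H2 (1 atm), Pd/C, EtOAc/MeOH, rt
Reagents that add atoms: none
Why: Catalytic hydrogenolysis of the benzyl aryl ether should free the phenol under neutral conditions that leave the aryl methyl ethers and both indoles intact.

**Compound list**

1 | 6‑methoxy‑1H‑indole | COc1ccc2cc[nH]c2c1 | starting material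
2 | 2,5‑dichloro‑1,4‑benzoquinone | O=C1C=C(Cl)C(=O)C=C1Cl | starting material
3 | 2,5‑dichloro‑3‑(6‑methoxy‑1H‑indol‑3‑yl)benzene‑1,4‑diol | COc1ccc2c(-c3c(O)c(Cl)cc(O)c3Cl)c[nH]c2c1 | intermediate
4 | 2,5‑dichloro‑3‑(6‑methoxy‑1H‑indol‑3‑yl)cyclohexa‑2,5‑diene‑1,4‑dione | COc1ccc2c(C3=C(Cl)C(=O)C=C(Cl)C3=O)c[nH]c2c1 | intermediate
5 | 5‑(benzyloxy)‑1H‑indole | c1ccc(COc2ccc3[nH]ccc3c2)cc1 | starting material
6 | 2‑[5‑(benzyloxy)‑1H‑indol‑3‑yl]‑3,6‑dichloro‑5‑(6‑methoxy‑1H‑indol‑3‑yl)benzene‑1,4‑diol | COc1ccc2c(-c3c(O)c(Cl)c(-c4c[nH]c5ccc(OCc6ccccc6)cc45)c(O)c3Cl)c[nH]c2c1 | intermediate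
7 | 2‑[5‑(benzyloxy)‑1H‑indol‑3‑yl]‑3,6‑dichloro‑5‑(6‑methoxy‑1H‑indol‑3‑yl)cyclohexa‑2,5‑diene‑1,4‑dione | COc1ccc2c(C3=C(Cl)C(=O)C(c4c[nH]c5ccc(OCc6ccccc6)cc45)=C(Cl)C3=O)c[nH]c2c1 | intermediate
8 | 2‑[5‑(benzyloxy)‑1H‑indol‑3‑yl]‑3,6‑dimethoxy‑5‑(6‑methoxy‑1H‑indol‑3‑yl)cyclohexa‑2,5‑diene‑1,4‑dione | COc1ccc2c(C3=C(OC)C(=O)C(c4c[nH]c5ccc(OCc6ccccc6)cc45)=C(OC)C3=O)c[nH]c2c1 | intermediate
9 | 2‑[5‑(benzyloxy)‑1H‑indol‑3‑yl]‑3,6‑dimethoxy‑5‑(6‑methoxy‑1H‑indol‑3‑yl)benzene‑1,4‑diol | COc1ccc2c(-c3c(OC)c(O)c(-c4c[nH]c5ccc(OCc6ccccc6)cc45)c(OC)c3O)c[nH]c2c1 | intermediate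
10 | 5‑(benzyloxy)‑3‑[4‑(6‑methoxy‑1H‑indol‑3‑yl)‑2,3,5,6‑tetramethoxyphenyl]‑1H‑indole | COc1ccc2c(-c3c(OC)c(OC)c(-c4c[nH]c5ccc(OCc6ccccc6)cc45)c(OC)c3OC)c[nH]c2c1 | intermediate
11 | 3‑[4‑(6‑methoxy‑1H‑indol‑3‑yl)‑2,3,5,6‑tetramethoxyphenyl]‑1H‑indol‑5‑ol | COc1ccc2c(-c3c(OC)c(OC)c(-c4c[nH]c5ccc(O)cc45)c(OC)c3OC)c[nH]c2c1 | target

**Totals**

Total step count: 5. Longest linear sequence: 5 steps (2 → 4 → 7 → 8 → 10 → 11).

**Steps most likely to fail**

Step 2. The second addition may stall because the quinone is already deactivated by one indolyl donor, and acid‑induced self‑condensation of the electron‑rich indole or ipso attack at a chlorine‑bearing carbon may then take over. The fallback makes the same bond by Suzuki–Miyaura coupling; it sets out from 4 and 5 and comes back at 8, so it replaces steps 2 and 3. Compound 4 would be treated with NaOMe in MeOH to give 2,5‑dimethoxy‑3‑(6‑methoxy‑1H‑indol‑3‑yl)cyclohexa‑2,5‑diene‑1,4‑dione F1. Its remaining ring C–H, the α‑carbon of a vinylogous ester, would be brominated with NBS in DMF at 0 °C to 2‑bromo‑3,6‑dimethoxy‑5‑(6‑methoxy‑1H‑indol‑3‑yl)cyclohexa‑2,5‑diene‑1,4‑dione F2. Compound 5 would be converted with Boc2O and DMAP into tert‑butyl 5‑(benzyloxy)indole‑1‑carboxylate F3, brominated at C3 with NBS to tert‑butyl 5‑(benzyloxy)‑3‑bromoindole‑1‑carboxylate F4, and borylated (B2pin2, PdCl2(dppf), KOAc, dioxane, 80 °C) to tert‑butyl 5‑(benzyloxy)‑3‑(4,4,5,5‑tetramethyl‑1,3,2‑dioxaborolan‑2‑yl)indole‑1‑carboxylate F5. Coupling of F2 and F5 (PdCl2(dppf), K3PO4, dioxane, 80 °C) should give tert‑butyl 5‑(benzyloxy)‑3‑[2,5‑dimethoxy‑4‑(6‑methoxy‑1H‑indol‑3‑yl)‑3,6‑dioxocyclohexa‑1,4‑dien‑1‑yl]indole‑1‑carboxylate F6. Methanolysis of the carbamate (NaOMe, MeOH, rt) then returns 8.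

Step 4. The indole nitrogens may be methylated in competition, the two hindered phenols may be methylated incompletely, or the hydroquinone may re‑oxidise in air before it is alkylated. The fallback protects both nitrogens so that forcing alkylation can be used; it sets out from 8 and comes back at 10. Compound 8 would be treated with Boc2O and DMAP in MeCN to give tert‑butyl 5‑(benzyloxy)‑3‑{4‑[1‑(tert‑butoxycarbonyl)‑6‑methoxy‑1H‑indol‑3‑yl]‑2,5‑dimethoxy‑3,6‑dioxocyclohexa‑1,4‑dien‑1‑yl}indole‑1‑carboxylate F8. Reduction with Na2S2O4 in THF/H2O would give tert‑butyl 5‑(benzyloxy)‑3‑{4‑[1‑(tert‑butoxycarbonyl)‑6‑methoxy‑1H‑indol‑3‑yl]‑3,6‑dihydroxy‑2,5‑dimethoxyphenyl}indole‑1‑carboxylate F9. Methylation with excess MeI and Cs2CO3 in DMF would give tert‑butyl 5‑(benzyloxy)‑3‑{4‑[1‑(tert‑butoxycarbonyl)‑6‑methoxy‑1H‑indol‑3‑yl]‑2,3,5,6‑tetramethoxyphenyl}indole‑1‑carboxylate F10. Methanolysis of both carbamates (K2CO3, MeOH, reflux) then returns 10.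

Step 3. The second substitution may stay incomplete once the first methoxy group has lowered the electrophilicity of the quinone, or adventitious hydroxide may hydrolyse the product to a hydroxyquinone. The fallback turns the hydrolysis into the intended path and forms the O–CH3 bonds by alkylation; it sets out from 7 and comes back at 8. Compound 7 would be heated with NaOH in MeOH/H2O to give 2‑[5‑(benzyloxy)‑1H‑indol‑3‑yl]‑3,6‑dihydroxy‑5‑(6‑methoxy‑1H‑indol‑3‑yl)cyclohexa‑2,5‑diene‑1,4‑dione F7. O‑Methylation of this vinylogous acid (Me2SO4, K2CO3, acetone, rt) then returns 8.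

**Further compounds**

F1 | step 2 | 2,5‑dimethoxy‑3‑(6‑methoxy‑1H‑indol‑3‑yl)cyclohexa‑2,5‑diene‑1,4‑dione | COc1ccc2c(C3=C(OC)C(=O)C=C(OC)C3=O)c[nH]c2c1
F2 | step 2 | 2‑bromo‑3,6‑dimethoxy‑5‑(6‑methoxy‑1H‑indol‑3‑yl)cyclohexa‑2,5‑diene‑1,4‑dione | COc1ccc2c(C3=C(OC)C(=O)C(Br)=C(OC)C3=O)c[nH]c2c1
F3 | step 2 | tert‑butyl 5‑(benzyloxy)indole‑1‑carboxylate | CC(C)(C)OC(=O)n1ccc2cc(OCc3ccccc3)ccc21
F4 | step 2 | tert‑butyl 5‑(benzyloxy)‑3‑bromoindole‑1‑carboxylate | CC(C)(C)OC(=O)n1cc(Br)c2cc(OCc3ccccc3)ccc21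
F5 | step 2 | tert‑butyl 5‑(benzyloxy)‑3‑(4,4,5,5‑tetramethyl‑1,3,2‑dioxaborolan‑2‑yl)indole‑1‑carboxylate | CC(C)(C)OC(=O)n1cc(B2OC(C)(C)C(C)(C)O2)c2cc(OCc3ccccc3)ccc21
F6 | step 2 | tert‑butyl 5‑(benzyloxy)‑3‑[2,5‑dimethoxy‑4‑(6‑methoxy‑1H‑indol‑3‑yl)‑3,6‑dioxocyclohexa‑1,4‑dien‑1‑yl]indole‑1‑carboxylate | COc1ccc2c(C3=C(OC)C(=O)C(c4cn(C(=O)OC(C)(C)C)c5ccc(OCc6ccccc6)cc45)=C(OC)C3=O)c[nH]c2c1
F7 | step 3 | 2‑[5‑(benzyloxy)‑1H‑indol‑3‑yl]‑3,6‑dihydroxy‑5‑(6‑methoxy‑1H‑indol‑3‑yl)cyclohexa‑2,5‑diene‑1,4‑dione | COc1ccc2c(C3=C(O)C(=O)C(c4c[nH]c5ccc(OCc6ccccc6)cc45)=C(O)C3=O)c[nH]c2c1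
F8 | step 4 | tert‑butyl 5‑(benzyloxy)‑3‑{4‑[1‑(tert‑butoxycarbonyl)‑6‑methoxy‑1H‑indol‑3‑yl]‑2,5‑dimethoxy‑3,6‑dioxocyclohexa‑1,4‑dien‑1‑yl}indole‑1‑carboxylate | COc1ccc2c(C3=C(OC)C(=O)C(c4cn(C(=O)OC(C)(C)C)c5ccc(OCc6ccccc6)cc45)=C(OC)C3=O)cn(C(=O)OC(C)(C)C)c2c1
F9 | step 4 | tert‑butyl 5‑(benzyloxy)‑3‑{4‑[1‑(tert‑butoxycarbonyl)‑6‑methoxy‑1H‑indol‑3‑yl]‑3,6‑dihydroxy‑2,5‑dimethoxyphenyl}indole‑1‑carboxylate | COc1ccc2c(-c3c(OC)c(O)c(-c4cn(C(=O)OC(C)(C)C)c5ccc(OCc6ccccc6)cc45)c(OC)c3O)cn(C(=O)OC(C)(C)C)c2c1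
F10 | step 4 | tert‑butyl 5‑(benzyloxy)‑3‑{4‑[1‑(tert‑butoxycarbonyl)‑6‑methoxy‑1H‑indol‑3‑yl]‑2,3,5,6‑tetramethoxyphenyl}indole‑1‑carboxylate | COc1ccc2c(-c3c(OC)c(OC)c(-c4cn(C(=O)OC(C)(C)C)c5ccc(OCc6ccccc6)cc45)c(OC)c3OC)cn(C(=O)OC(C)(C)C)c2c1
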